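**Plan**

- Retrosynthesis (bicyclo[3.2.1]oct-3-ene-2,8-dione numbering): after O-demethylation, cut C3=C4 (aldol condensation), then the C1–C2 acyl bond, the styryl C=C, the C5–C8 bond (Claisen condensation) and the two aryl–C bonds at C6 and C7 (conjugate arylations).
- Enabling feature: in the six-membered ring C1–C2–C3–C4–C5–C8, the carbons C2, C4 and C8 are 1,3,5-related carbonyl-level positions (a dearomatized resorcinol, i.e. a triketide). With C4 carried as a ketone, C5 is a ketone α-carbon five atoms from the C8 ester carbon.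
- Forward: dienyl keto ester → two aryl groups added → cyclopentanone ring (C1, C5, C6, C7, C8) closed by the C5–C8 Claisen condensation → styryl and acetyl groups attached → six-membered ring closed by the C3–C4 aldol condensation → phenols freed.
- Stereochemistry: C6 and C7 come from two ligand-controlled Rh-catalysed 1,4-additions. C5 and C1 are enolizable and are fixed only when the bridge forms; the bridge must be cis, and the endo aryl is tolerated only next to the trigonal C2.

Key step: step 4

Assumption: for linear (E)-acceptors the (S)-BINAP–rhodium catalyst is taken to deliver the aryl group to the Si face of the α-carbon (C5 of 3, C2 of 5); if the sense proves opposite, the antipodal ligand is used in steps 2 and 3.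

**Step 1**
Reactants: 1 ethyl (E)-4-oxobut-2-enoate; 2 1-(triphenyl-λ5-phosphanylidene)propan-2-one
Product: 3 ethyl (2E,4E)-6-oxohepta-2,4-dienoate
Conditions: CH2Cl2, 0 °C to rt
Reagents that add atoms: none
Why: Wittig olefination with a stabilized acyl ylide should be chemoselective for the aldehyde and E-selective, giving the (2E,4E)-dienyl keto ester.

**Step 2**
Reactants: 3 ethyl (2E,4E)-6-oxohepta-2,4-dienoate; 4 (3,5-dimethoxyphenyl)boronic acid
Product: 5 ethyl (2E,4S)-4-(3,5-dimethoxyphenyl)-6-oxohept-2-enoate
Conditions: [Rh(OH)((S)-BINAP)]2 (cat.), dioxane/H2O 10:1, 35 °C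
Reagents that add atoms: none
Why: Hayashi–Miyaura 1,4-addition in which the aryl–rhodium species should insert at C4, which is β to the ketone and δ to the ester and hence the most electrophilic site, with the BINAP ligand fixing the C4 configuration by face-selective carbometalation before the less reactive enoate reacts.

**Step 3**
Reactants: 5 ethyl (2E,4S)-4-(3,5-dimethoxyphenyl)-6-oxohept-2-enoate; 6 (3,4-dimethoxyphenyl)boronic acid
Product: 7 ethyl (3S,4S)-3-(3,4-dimethoxyphenyl)-4-(3,5-dimethoxyphenyl)-6-oxoheptanoate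
Conditions: [Rh(OH)((S)-BINAP)]2 (cat.), dioxane/H2O 10:1, 90 °C
Reagents that add atoms: none
Why: A second Hayashi–Miyaura 1,4-addition, now to the remaining enoate, in which the ligand should control the face at C3, while the base-free hydroxo-rhodium conditions are chosen to avoid enolate chemistry of the methyl ketone.

**Step 4**
Reactants: 7 ethyl (3S,4S)-3-(3,4-dimethoxyphenyl)-4-(3,5-dimethoxyphenyl)-6-oxoheptanoate
Product: 8 (2R,3R,4S)-2-acetyl-4-(3,4-dimethoxyphenyl)-3-(3,5-dimethoxyphenyl)cyclopentan-1-one
Conditions: NaOEt, EtOH, 60 °C; then aq. HCl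
Reagents that add atoms: none
Why: Ethoxide reversibly deprotonates 7 at C5, the ketone α-carbon (far more acidic than the ester α-CH2), and this enolate adds to the ester carbonyl C1 five atoms away; loss of ethoxide and deprotonation of the new β-diketone complete an intramolecular Claisen condensation of the Dieckmann type, whose closest precedent is the alkoxide cyclization of 6-oxoheptanoates to 2-acetylcyclopentanones. The cyclopentanone ring (C1, C5, C6, C7 and C8 of the later bicycle) closes in the 5-(enolexo)-exo-trig mode by the new C5–C1 bond, which becomes the C5–C8 bond of the target. The one new stereocentre, C2 of 8, lies between two carbonyl groups and is set under thermodynamic control trans to the C3 aryl group (the compound should be largely enolized), while C3 and C4 are not acidic and keep the configuration from steps 2 and 3. The selectivity needed is regiochemical among three enolizable positions: closure from the methyl group would need a seven-membered transition state and aldol addition of the ester enolate to the ketone is reversible, so all pathways should drain into the stabilized five-ring β-diketonate. The C6 ketone of 7 is the oxidation-level helper that makes C5 nucleophilic; it is removed in step 7, where it becomes the alkene carbon C4.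

**Step 5**
Reactants: 8 (2R,3R,4S)-2-acetyl-4-(3,4-dimethoxyphenyl)-3-(3,5-dimethoxyphenyl)cyclopentan-1-one; 9 3,4-dimethoxybenzaldehyde
Product: 11 (2S,3R,4S)-4-(3,4-dimethoxyphenyl)-3-(3,5-dimethoxyphenyl)-2-[(E)-3-(3,4-dimethoxyphenyl)prop-2-enoyl]cyclopentan-1-one, via aldol adduct 10 (not isolated)
Conditions: LiN(iPr)2 (2.2 equiv), THF, −78 to 0 °C; 9, −78 °C; then 2 M HCl, THF, 40 °C
Reagents that add atoms: none
Why: Aldol condensation through the 1,3-dianion of the β-diketone, whose second deprotonation should occur at the terminal methyl group, followed by acid dehydration of the benzylic carbinol to the E enone; any dihydropyranone formed by oxa-conjugate addition should reopen under the strongly basic conditions of step 6.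

**Step 6**
Reactants: 11 (2S,3R,4S)-4-(3,4-dimethoxyphenyl)-3-(3,5-dimethoxyphenyl)-2-[(E)-3-(3,4-dimethoxyphenyl)prop-2-enoyl]cyclopentan-1-one; 12 N-methoxy-N-methylacetamide
Product: 13 (2R,3R,4R,5R)-2-acetyl-3-(3,4-dimethoxyphenyl)-4-(3,5-dimethoxyphenyl)-5-[(E)-3-(3,4-dimethoxyphenyl)prop-2-enoyl]cyclopentan-1-one
Conditions: LiN(iPr)2 (3.2 equiv), THF, −78 to −20 °C; 12; then aq. HCl
Reagents that add atoms: none
Why: C-acylation of the β-diketone dianion at the only remaining α′-position with an N-methoxy-N-methyl amide (stable tetrahedral intermediate, no over-addition) should give the 1,3,5-triketone, whose two acyl-bearing ring carbons are enolizable so that their configuration is not yet fixed.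

**Step 7**
Reactants: 13 (2R,3R,4R,5R)-2-acetyl-3-(3,4-dimethoxyphenyl)-4-(3,5-dimethoxyphenyl)-5-[(E)-3-(3,4-dimethoxyphenyl)prop-2-enoyl]cyclopentan-1-one
Product: 15 (1S,5R,6R,7R)-7-(3,4-dimethoxyphenyl)-6-(3,5-dimethoxyphenyl)-4-[(E)-2-(3,4-dimethoxyphenyl)ethenyl]bicyclo[3.2.1]oct-3-ene-2,8-dione, via bridged aldol 14 (not isolated)
Conditions: TsOH·H2O (cat.), PhMe, 4 Å MS, 80 °C
Reagents that add atoms: none
Why: Intramolecular aldol condensation of a 1,3,5-triketone that cannot aromatize (polyketide-type cyclization): the enol of the acetyl methyl group attacks the cinnamoyl carbonyl from the 2,5-cis epimer reached by enolization, dehydration can only give C3=C4 because a bridgehead alkene is impossible, and the isomer with the 3,4-dimethoxyphenyl group endo next to trigonal C2 should be favoured because an endo aryl group next to tetrahedral C4 would clash with its equatorial substituent.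

**Step 8**
Reactants: 15 (1S,5R,6R,7R)-7-(3,4-dimethoxyphenyl)-6-(3,5-dimethoxyphenyl)-4-[(E)-2-(3,4-dimethoxyphenyl)ethenyl]bicyclo[3.2.1]oct-3-ene-2,8-dione
Product: 16 jezonodione, (1S,5R,6R,7R)-7-(3,4-dihydroxyphenyl)-6-(3,5-dihydroxyphenyl)-4-[(E)-2-(3,4-dihydroxyphenyl)ethenyl]bicyclo[3.2.1]oct-3-ene-2,8-dione
Conditions: BBr3, CH2Cl2, −78 to 0 °C; then H2O
Reagents that add atoms: none
Why: Lewis-acid cleavage of the six aryl methyl ethers under non-basic conditions, chosen so that the non-enolizable bridged 1,3-diketone is not exposed to nucleophilic base (retro-Claisen opening); no stereocentre is touched.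

**Compound list**

1 | ethyl (E)-4-oxobut-2-enoate | CCOC(=O)/C=C/C=O | starting material
2 | 1-(triphenyl-λ5-phosphanylidene)propan-2-one | CC(=O)C=P(c1ccccc1)(c1ccccc1)c1ccccc1 | starting material
3 | ethyl (2E,4E)-6-oxohepta-2,4-dienoate | CCOC(=O)/C=C/C=C/C(C)=O | intermediate
4 | (3,5-dimethoxyphenyl)boronic acid | COc1cc(OC)cc(B(O)O)c1 | starting material
5 | ethyl (2E,4S)-4-(3,5-dimethoxyphenyl)-6-oxohept-2-enoate | CCOC(=O)/C=C/[C@H](CC(C)=O)c1cc(OC)cc(OC)c1 | intermediate
6 | (3,4-dimethoxyphenyl)boronic acid | COc1ccc(B(O)O)cc1OC | starting material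
7 | ethyl (3S,4S)-3-(3,4-dimethoxyphenyl)-4-(3,5-dimethoxyphenyl)-6-oxoheptanoate | CCOC(=O)C[C@H](c1ccc(OC)c(OC)c1)[C@H](CC(C)=O)c1cc(OC)cc(OC)c1 | intermediate
8 | (2R,3R,4S)-2-acetyl-4-(3,4-dimethoxyphenyl)-3-(3,5-dimethoxyphenyl)cyclopentan-1-one (keto form; all-trans) | CC(=O)[C@@H]1C(=O)C[C@H](c2ccc(OC)c(OC)c2)[C@H]1c3cc(OC)cc(OC)c3 | intermediate
9 | 3,4-dimethoxybenzaldehyde | COc1ccc(C=O)cc1OC | starting material
10 | (2S,3R,4S)-4-(3,4-dimethoxyphenyl)-3-(3,5-dimethoxyphenyl)-2-[3-(3,4-dimethoxyphenyl)-3-hydroxypropanoyl]cyclopentan-1-one (carbinol configuration not defined) | O=C(CC(O)c1ccc(OC)c(OC)c1)[C@@H]1C(=O)C[C@H](c2ccc(OC)c(OC)c2)[C@H]1c3cc(OC)cc(OC)c3 | intermediate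
11 | (2S,3R,4S)-4-(3,4-dimethoxyphenyl)-3-(3,5-dimethoxyphenyl)-2-[(E)-3-(3,4-dimethoxyphenyl)prop-2-enoyl]cyclopentan-1-one | O=C(/C=C/c1ccc(OC)c(OC)c1)[C@@H]1C(=O)C[C@H](c2ccc(OC)c(OC)c2)[C@H]1c3cc(OC)cc(OC)c3 | intermediate
12 | N-methoxy-N-methylacetamide | CC(=O)N(C)OC | starting material
13 | (2R,3R,4R,5R)-2-acetyl-3-(3,4-dimethoxyphenyl)-4-(3,5-dimethoxyphenyl)-5-[(E)-3-(3,4-dimethoxyphenyl)prop-2-enoyl]cyclopentan-1-one (all-trans keto form; C2 and C5 enolizable) | CC(=O)[C@@H]1C(=O)[C@@H](C(=O)/C=C/c2ccc(OC)c(OC)c2)[C@H](c2cc(OC)cc(OC)c2)[C@H]1c3ccc(OC)c(OC)c3 | intermediate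
14 | (1S,5R,6R,7R)-7-(3,4-dimethoxyphenyl)-6-(3,5-dimethoxyphenyl)-4-[(E)-2-(3,4-dimethoxyphenyl)ethenyl]-4-hydroxybicyclo[3.2.1]octane-2,8-dione (C4 configuration not defined) | O=C1CC(O)(/C=C/c2ccc(OC)c(OC)c2)[C@@H]2C(=O)[C@H]1[C@H](c1ccc(OC)c(OC)c1)[C@H]2c1cc(OC)cc(OC)c1 | intermediate
15 | (1S,5R,6R,7R)-7-(3,4-dimethoxyphenyl)-6-(3,5-dimethoxyphenyl)-4-[(E)-2-(3,4-dimethoxyphenyl)ethenyl]bicyclo[3.2.1]oct-3-ene-2,8-dione | O=C1C=C(/C=C/c2ccc(OC)c(OC)c2)[C@@H]2C(=O)[C@H]1[C@H](c1ccc(OC)c(OC)c1)[C@H]2c1cc(OC)cc(OC)c1 | intermediate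
16 | jezonodione, (1S,5R,6R,7R)-7-(3,4-dihydroxyphenyl)-6-(3,5-dihydroxyphenyl)-4-[(E)-2-(3,4-dihydroxyphenyl)ethenyl]bicyclo[3.2.1]oct-3-ene-2,8-dione | O=C1C=C(/C=C/c2ccc(O)c(O)c2)[C@@H]2C(=O)[C@H]1[C@H](c1ccc(O)c(O)c1)[C@H]2c1cc(O)cc(O)c1 | target

**Step count and risks**

Total steps: 8. Longest linear sequence: 8 steps (1 to 16).

Steps most likely to fail:

Step 7. The bridging aldol addition may stay on the side of the open triketone. It may also be outrun by conjugate addition of an enolized 1,3-dicarbonyl unit (through oxygen or through the ring carbon) to the cinnamoyl group, and dehydration may be slow. The fallback sets out from 11 and rejoins the route at 15. The dianion of 11 (LiN(iPr)2) is acylated at C5 with N-methoxy-N-methyl-2-(trimethylsilyl)acetamide to give the 2-[(trimethylsilyl)acetyl] analogue of 13 F1. Catalytic Me3SiOTf in CH2Cl2 brings about the 1,3-shift of silicon from carbon to oxygen and gives the terminal trimethylsilyl enol ether of 13 F2, in which only the methyl-derived carbon is nucleophilic while the ring carbons stay enolizable. TiCl4 at −78 °C then closes the ring by an intramolecular Mukaiyama aldol addition to the cinnamoyl carbonyl (the conjugate mode would need an eight-membered ring) to give 14. Compound 14 is isolated and dehydrated with catalytic TsOH to 15.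

Step 3. Carbometalation of the hindered, γ-branched enoate may be slow at a temperature at which the catalyst decays. Diastereoselectivity may erode if ligand and substrate preferences are mismatched, and the methyl ketone may undergo intramolecular conjugate addition or alkene migration. The fallback sets out from 5 and rejoins the route at 7. (3,4-(MeO)2C6H3)2CuLi (from the aryllithium and CuBr·SMe2) with Me3SiCl in THF at −78 °C adds the aryl group under substrate control, with the C4 aryl group anti to the incoming nucleophile. This should favour the same 3,4-relationship and give the ethyl trimethylsilyl ketene acetal of 7 F3, which dilute aqueous acid hydrolyses to 7.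

Step 8. Cleavage of six methyl ethers on the strained, non-enolizable 1,3-diketone may be accompanied by HBr addition to the dienone, acid-induced skeletal cleavage or arylation. The fallback sets out from 13 and rejoins the route at 16. BBr3 is applied at the stage of the more robust triketone and gives the hexa-O-demethyl analogue of 13 F4. The acid-mediated aldol condensation of step 7 is then run last on F4 and gives 16 directly.

**Further compounds**

F1 | step 7 | 2-[(trimethylsilyl)acetyl] analogue of 13 (same ring configuration) | C[Si](C)(C)CC(=O)[C@@H]1C(=O)[C@@H](C(=O)/C=C/c2ccc(OC)c(OC)c2)[C@H](c2cc(OC)cc(OC)c2)[C@H]1c3ccc(OC)c(OC)c3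
F2 | step 7 | terminal trimethylsilyl enol ether of 13, 2-[1-(trimethylsilyloxy)ethenyl] analogue | C=C(O[Si](C)(C)C)[C@@H]1C(=O)[C@@H](C(=O)/C=C/c2ccc(OC)c(OC)c2)[C@H](c2cc(OC)cc(OC)c2)[C@H]1c3ccc(OC)c(OC)c3
F3 | step 3 | ethyl trimethylsilyl ketene acetal of 7 (alkene geometry not defined) | CCOC(O[Si](C)(C)C)=C[C@H](c1ccc(OC)c(OC)c1)[C@H](CC(C)=O)c1cc(OC)cc(OC)c1
F4 | step 8 | hexa-O-demethyl analogue of 13 (hexahydroxy triketone) | CC(=O)[C@@H]1C(=O)[C@@H](C(=O)/C=C/c2ccc(O)c(O)c2)[C@H](c2cc(O)cc(O)c2)[C@H]1c3ccc(O)c(O)c3
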